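**Retrosynthetic overview**

1. Locants: ring C1 (stereocentre) to C14, methyls on C4 and C12, carboxyl on C8, side chain C15–C19 on C1. The strategy rests on ring atoms C6, C7, C8 and the carboxyl carbon, flanked by allylic C5 and primary C9: together they are the four-carbon backbone of methyl acetoacetate.
2. Acid 33 ⇐ keto ester 30 (Z-enol triflate, triflate-to-hydrogen exchange, saponification). 30 ⇐ dielectrophile 26 + methyl acetoacetate 27 by cutting C5–C6 and C8–C9; this one step closes the 14-membered carbocycle, the only ring.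
3. 26 ⇐ alkyne 19 (E C11=C12 by methylalumination, C9–C10 from ethylene oxide 20) ⇐ keto aldehyde 13 (Z C3=C4 by Still–Gennari olefination).
4. 13 ⇐ epoxide 11 by periodic acid cleavage of the cyclohexane ring of (R)-limonene 1, the source of C1. The side chain comes from the isopropenyl group by ozonolysis, Horner–Wadsworth–Emmons olefination (E C15=C16) and copper-catalysed coupling with the Grignard reagent of bromide 9 (C17–C18).

Key step: step 17

Remark on the chemistry (assumption): 2–12 are carried as epoxide or diol diastereomer mixtures, 15–16 as carbinol epimers and 30 as C8 epimers; these centres are erased in steps 7, 11 and 18, so only the limonene-derived centre C1 has to be preserved.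

**Route**

Step 1
Reactants: 1 (R)-limonene
Product: 2 (4R)-limonene 1,2-oxide (cis/trans mixture at the epoxide)
Conditions: mCPBA (1.0 equiv), CH2Cl2, 0 °C
Reagents that add atoms: mCPBA (3-chloroperoxybenzoic acid), OOC(=O)c1cccc(Cl)c1
Why: Prilezhaev epoxidation is expected to take the electron-rich trisubstituted ring alkene in preference to the 1,1-disubstituted isopropenyl group, the two new epoxide centres need no control because both are destroyed in step 7, and the future C1 centre is untouched.

Step 2
Reactants: 2 (4R)-limonene 1,2-oxide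
Product: 4 (4R)-4-acetyl-1-methyl-7-oxabicyclo[4.1.0]heptane, via secondary ozonide 3 (not isolated)
Conditions: O3, CH2Cl2, −78 °C; then Me2S, −78 °C → rt
Reagents that add atoms: ozone, [O-][O+]=O
Why: Ozonolysis with reductive dimethyl sulfide work-up cleaves the only remaining alkene to the methyl ketone, the epoxide being inert to ozone, and the neutral conditions should leave the now α-carbonyl C1 centre unepimerised.

Step 3
Reactants: 4 (4R)-4-acetyl-1-methyl-7-oxabicyclo[4.1.0]heptane
Product: 5 ethyl (2E)-3-[(4R)-1-methyl-7-oxabicyclo[4.1.0]heptan-4-yl]but-2-enoate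
Conditions: (EtO)2P(O)CH2CO2Et (1.5 equiv), NaH (1.4 equiv), THF, 0 °C → rt; minor Z isomer removed by chromatography
Reagents that add atoms: triethyl phosphonoacetate, CCOC(=O)CP(=O)(OCC)OCC
Why: Horner–Wadsworth–Emmons olefination of an α-branched methyl ketone is steered towards the E enoate (ester trans to the bulky ring carbon), and the weakly basic phosphonate anion, kept in excess over the hydride, should not enolise the ketone towards C1.

Step 4
Reactants: 5 ethyl (2E)-3-[(4R)-1-methyl-7-oxabicyclo[4.1.0]heptan-4-yl]but-2-enoate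
Product: 6 (2E)-3-[(4R)-1-methyl-7-oxabicyclo[4.1.0]heptan-4-yl]but-2-en-1-ol
Conditions: diisobutylaluminium hydride (2.5 equiv), CH2Cl2, −78 °C
Reagents that add atoms: none
Why: Hydride 1,2-reduction of the enoate with diisobutylaluminium hydride at low temperature gives the E allylic alcohol, a trisubstituted epoxide being opened by this reagent only at much higher temperature.

Step 5
Reactants: 6 (2E)-3-[(4R)-1-methyl-7-oxabicyclo[4.1.0]heptan-4-yl]but-2-en-1-ol
Product: 8 (4R)-4-[(2E)-4-bromobut-2-en-2-yl]-1-methyl-7-oxabicyclo[4.1.0]heptane, via allylic mesylate 7 (not isolated)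
Conditions: MsCl, Et3N, CH2Cl2, −40 °C; then LiBr, THF, −40 → 0 °C
Reagents that add atoms: lithium bromide, [Li+].[Br-]
Why: Sulfonylation followed by SN2 displacement with bromide converts the primary allylic alcohol into the bromide without allylic transposition or change of alkene geometry, under conditions that epoxy allylic alcohols of the terpene series tolerate.

Step 6
Reactants: 8 (4R)-4-[(2E)-4-bromobut-2-en-2-yl]-1-methyl-7-oxabicyclo[4.1.0]heptane; 9 1-bromo-2-methylprop-1-ene
Product: 11 (4R)-1-methyl-4-[(2E)-6-methylhepta-2,5-dien-2-yl]-7-oxabicyclo[4.1.0]heptane, via 2-methylprop-1-enylmagnesium bromide 10 (not isolated)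
Conditions: 9, Mg, THF, reflux; then 8, CuI (5 mol %), THF, −40 → 0 °C
Reagents that add atoms: none
Why: Copper-catalysed allylic substitution of a primary allylic bromide by an alkenyl Grignard reagent should occur at the unhindered α-carbon (γ-attack would build a quaternary centre) with retention of both alkene geometries, and it is fast at a temperature at which the trisubstituted epoxide does not react.

Step 7
Reactants: 11 (4R)-1-methyl-4-[(2E)-6-methylhepta-2,5-dien-2-yl]-7-oxabicyclo[4.1.0]heptane
Product: 13 (3R)-3-[(2E)-6-methylhepta-2,5-dien-2-yl]-6-oxoheptanal, via trans-diol 12 (not isolated)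
Conditions: H5IO6 (1.2 equiv), THF/H2O, 0 °C → rt
Reagents that add atoms: water, O
Why: Periodic acid hydrolyses the epoxide and cleaves the resulting 1,2-diol (Malaprade-type glycol cleavage) without touching trisubstituted alkenes, which erases both epoxide centres and unveils the C3 aldehyde and the C12 methyl ketone on either side of the unchanged C1 centre.

Step 8
Reactants: 13 (3R)-3-[(2E)-6-methylhepta-2,5-dien-2-yl]-6-oxoheptanal
Product: 14 ethyl (2Z,5R)-2-methyl-5-[(2E)-6-methylhepta-2,5-dien-2-yl]-8-oxonon-2-enoate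
Conditions: (CF3CH2O)2P(O)CH(CH3)CO2Et (1.1 equiv), potassium bis(trimethylsilyl)amide, 18-crown-6, THF, −78 °C
Reagents that add atoms: ethyl 2-[bis(2,2,2-trifluoroethoxy)phosphoryl]propanoate, CCOC(=O)C(C)P(=O)(OCC(F)(F)F)OCC(F)(F)F
Why: Still–Gennari olefination gives the Z trisubstituted enoate under kinetic control (fast irreversible collapse of the adduct from the electron-poor phosphonate with a crown-separated potassium ion), and at −78 °C the phosphonate anion should add to the aldehyde only and leave the methyl ketone untouched.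

Step 9
Reactants: 14 ethyl (2Z,5R)-2-methyl-5-[(2E)-6-methylhepta-2,5-dien-2-yl]-8-oxonon-2-enoate
Product: 15 (2Z,5R)-2-methyl-5-[(2E)-6-methylhepta-2,5-dien-2-yl]non-2-ene-1,8-diol (mixture at the carbinol carbon)
Conditions: diisobutylaluminium hydride (5 equiv), CH2Cl2, −78 → 0 °C
Reagents that add atoms: none
Why: Exhaustive hydride reduction converts the enoate into the Z allylic alcohol without alkene isomerisation and the ketone into a secondary alcohol whose configuration is irrelevant because it is reoxidised in step 11.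

Step 10
Reactants: 15 (2Z,5R)-2-methyl-5-[(2E)-6-methylhepta-2,5-dien-2-yl]non-2-ene-1,8-diol
Product: 16 (5R,7Z)-9-[(tert-butyldiphenylsilyl)oxy]-8-methyl-5-[(2E)-6-methylhepta-2,5-dien-2-yl]non-7-en-2-ol
Conditions: t-BuPh2SiCl (1.05 equiv), imidazole, CH2Cl2, 0 °C
Reagents that add atoms: tert-butyl(chloro)diphenylsilane, CC(C)(C)[Si](Cl)(c1ccccc1)c1ccccc1
Why: Silylation with the bulky chlorosilane is selective for the primary allylic hydroxyl over the secondary one on steric grounds, and the silyl ether formed withstands the amide base, organoaluminium and organolithium reagents of steps 12 and 13.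

Step 11
Reactants: 16 (5R,7Z)-9-[(tert-butyldiphenylsilyl)oxy]-8-methyl-5-[(2E)-6-methylhepta-2,5-dien-2-yl]non-7-en-2-ol
Product: 17 (5R,7Z)-9-[(tert-butyldiphenylsilyl)oxy]-8-methyl-5-[(2E)-6-methylhepta-2,5-dien-2-yl]non-7-en-2-one
Conditions: Dess–Martin periodinane, CH2Cl2, rt
Reagents that add atoms: none
Why: Dess–Martin oxidation returns the methyl ketone under neutral conditions that leave the silyl ether, the Z allylic system and the skipped diene unchanged.

Step 12
Reactants: 17 (5R,7Z)-9-[(tert-butyldiphenylsilyl)oxy]-8-methyl-5-[(2E)-6-methylhepta-2,5-dien-2-yl]non-7-en-2-one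
Product: 19 tert-butyl{[(2Z,5R)-2-methyl-5-[(2E)-6-methylhepta-2,5-dien-2-yl]non-2-en-8-yn-1-yl]oxy}diphenylsilane, via enol diethyl phosphate 18 (not isolated)
Conditions: lithium diisopropylamide (1.1 equiv), THF, −78 °C; ClP(O)(OEt)2, −78 °C → rt; then lithium diisopropylamide (2.3 equiv), −78 °C → rt
Reagents that add atoms: none
Why: Kinetic deprotonation of the methyl ketone at the methyl group, O-phosphorylation and base-induced β-elimination of the terminal enol phosphate is the standard conversion of a methyl ketone into a terminal alkyne, and it takes place three carbons away from the C1 centre.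

Step 13
Reactants: 19 tert-butyl{[(2Z,5R)-2-methyl-5-[(2E)-6-methylhepta-2,5-dien-2-yl]non-2-en-8-yn-1-yl]oxy}diphenylsilane; 20 ethylene oxide
Product: 23 (3E,7R,9Z)-11-[(tert-butyldiphenylsilyl)oxy]-4,10-dimethyl-7-[(2E)-6-methylhepta-2,5-dien-2-yl]undeca-3,9-dien-1-ol, via alkenyldimethylalane 21 (not isolated), via lithium alkenyl(butyl)dimethylalanate 22 (not isolated)
Conditions: Me3Al (3 equiv), Cp2ZrCl2 (0.5 equiv), CH2Cl2, 0 °C → rt; volatiles removed, hexane; n-BuLi (1.0 equiv), THF, −78 → 0 °C; then 20 (excess), −30 °C → rt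
Reagents that add atoms: trimethylaluminium, C[Al](C)C
Why: Zirconium-catalysed methylalumination (Negishi carboalumination) adds methyl and aluminium syn across the terminal alkyne with methyl at the internal carbon, and the derived alanate opens ethylene oxide with retention at the alkenyl carbon, so the C11=C12 alkene should form E with C9 already in place as a primary alcohol.

Step 14
Reactants: 23 (3E,7R,9Z)-11-[(tert-butyldiphenylsilyl)oxy]-4,10-dimethyl-7-[(2E)-6-methylhepta-2,5-dien-2-yl]undeca-3,9-dien-1-ol
Product: 24 tert-butyl{[(2Z,5R,8E)-11-chloro-2,8-dimethyl-5-[(2E)-6-methylhepta-2,5-dien-2-yl]undeca-2,8-dien-1-yl]oxy}diphenylsilane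
Conditions: PPh3, N-chlorosuccinimide, THF, 0 °C → rt
Reagents that add atoms: N-chlorosuccinimide, ClN1C(=O)CCC1=O
Why: Appel-type chlorination through the alkoxyphosphonium ion replaces the primary homoallylic hydroxyl by chloride in an SN2 step under neutral conditions compatible with the silyl ether and the alkenes.

Step 15
Reactants: 24 tert-butyl{[(2Z,5R,8E)-11-chloro-2,8-dimethyl-5-[(2E)-6-methylhepta-2,5-dien-2-yl]undeca-2,8-dien-1-yl]oxy}diphenylsilane
Product: 25 (2Z,5R,8E)-11-chloro-2,8-dimethyl-5-[(2E)-6-methylhepta-2,5-dien-2-yl]undeca-2,8-dien-1-ol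
Conditions: n-Bu4NF, AcOH, THF, rt
Reagents that add atoms: none
Why: Fluoride-induced desilylation, buffered with acetic acid so that neither the primary chloride nor the Z allylic alcohol meets strong base, frees the C5 hydroxyl.

Step 16
Reactants: 25 (2Z,5R,8E)-11-chloro-2,8-dimethyl-5-[(2E)-6-methylhepta-2,5-dien-2-yl]undeca-2,8-dien-1-ol
Product: 26 (2Z,5R,8E)-1-bromo-11-chloro-2,8-dimethyl-5-[(2E)-6-methylhepta-2,5-dien-2-yl]undeca-2,8-diene
Conditions: CBr4, PPh3, CH2Cl2, −20 → 0 °C; used directly
Reagents that add atoms: carbon tetrabromide, BrC(Br)(Br)Br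
Why: Appel bromination converts the primary allylic alcohol into the bromide by direct SN2 displacement at low temperature, which should keep the Z geometry of C3=C4, and it does not touch the alkyl chloride.

Step 17
Reactants: 26 (2Z,5R,8E)-1-bromo-11-chloro-2,8-dimethyl-5-[(2E)-6-methylhepta-2,5-dien-2-yl]undeca-2,8-diene; 27 methyl acetoacetate
Product: 30 methyl (5Z,8R,11E)-5,11-dimethyl-8-[(2E)-6-methylhepta-2,5-dien-2-yl]-2-oxocyclotetradeca-5,11-diene-1-carboxylate (epimers at the carbon between the carbonyls), via acyclic chloro keto ester 28 (not isolated), via acyclic iodo keto ester 29 (not isolated)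
Conditions: 27 (1.05 equiv), NaH, THF, 0 °C; n-BuLi, 0 °C; 26, −78 → 0 °C; then syringe-pump addition into Cs2CO3, NaI, DMF, 70 °C (final about 2 mM)
Reagents that add atoms: none
Why: Deprotonation of 27 first at the central and then at the terminal carbon gives the acetoacetate dianion, whose terminal carbanion is far more nucleophilic than the stabilised internal site and displaces the primary allylic bromide of 26 by direct SN2 between −78 and 0 °C (the well-known γ-alkylation of β-keto ester dianions by allylic bromides), forming C5–C6 without allylic transposition or loss of the Z geometry at C3=C4. The product survives as its stabilised keto ester enolate 28, which on slow transfer into hot DMF containing Cs2CO3 and NaI undergoes Finkelstein exchange to iodide 29 and then intramolecular C-alkylation at C8, the closest known reaction type being the high-dilution caesium-mediated alkylative macrocyclisation of β-keto ester and malonate enolates. This second displacement forms C8–C9 and closes the 14-membered carbocycle in a 14-exo-tet mode with the enolate C7=C8 bond inside the ring. No stereocentre is set under control: C8 is formed as an enolisable mixture that step 18 erases, and C1 and the three existing alkenes lie away from the reacting atoms. The step needs the allylic bromide to react before the alkyl chloride, carbon rather than oxygen alkylation, and ring closure rather than chain growth; these are secured respectively by the large reactivity gap between an allylic bromide and an unactivated primary chloride towards the dianion at low temperature, by the soft caesium enolate meeting a soft primary iodide, and by syringe-pump addition that keeps the open-chain enolate at millimolar concentration.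

Step 18
Reactants: 30 methyl (5Z,8R,11E)-5,11-dimethyl-8-[(2E)-6-methylhepta-2,5-dien-2-yl]-2-oxocyclotetradeca-5,11-diene-1-carboxylate
Product: 31 methyl (1Z,5Z,8R,11E)-5,11-dimethyl-8-[(2E)-6-methylhepta-2,5-dien-2-yl]-2-{[(trifluoromethyl)sulfonyl]oxy}cyclotetradeca-1,5,11-triene-1-carboxylate
Conditions: NaH, THF, 0 °C; then PhNTf2, 0 °C → rt
Reagents that add atoms: N-phenylbis(trifluoromethanesulfonimide), O=S(=O)(N(c1ccccc1)S(=O)(=O)C(F)(F)F)C(F)(F)F
Why: O-sulfonylation of the sodium enolate of a β-keto ester, which is held in the chelated form with the enolate oxygen cis to the ester carbonyl, should give the Z enol triflate, and this removes the undefined C8 centre and fixes C6 cis to C9.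

Step 19
Reactants: 31 methyl (1Z,5Z,8R,11E)-5,11-dimethyl-8-[(2E)-6-methylhepta-2,5-dien-2-yl]-2-{[(trifluoromethyl)sulfonyl]oxy}cyclotetradeca-1,5,11-triene-1-carboxylate
Product: 32 methyl (1E,5Z,8R,11E)-5,11-dimethyl-8-[(2E)-6-methylhepta-2,5-dien-2-yl]cyclotetradeca-1,5,11-triene-1-carboxylate
Conditions: Pd(OAc)2 (5 mol %), PPh3 (10 mol %), HCO2H, n-Bu3N, DMF, 60 °C
Reagents that add atoms: none
Why: Palladium-catalysed formate hydrogenolysis of the enol triflate (oxidative addition to zerovalent palladium, formate exchange, loss of CO2 and C–H reductive elimination) replaces the triflate by hydrogen with retention of alkene geometry, which places the C7 hydrogen cis to the ester as in the target.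

Step 20
Reactants: 32 methyl (1E,5Z,8R,11E)-5,11-dimethyl-8-[(2E)-6-methylhepta-2,5-dien-2-yl]cyclotetradeca-1,5,11-triene-1-carboxylate
Product: 33 (1E,5Z,8R,11E)-5,11-dimethyl-8-[(2E)-6-methylhepta-2,5-dien-2-yl]cyclotetradeca-1,5,11-triene-1-carboxylic acid (CNP0112585.1)
Conditions: LiOH, THF/MeOH/H2O, 50 °C; then dilute HCl to pH 3
Reagents that add atoms: lithium hydroxide, [Li+].[OH-]
Why: Saponification of the methyl ester by acyl–oxygen cleavage followed by acidification gives the acid, the trisubstituted E enoate and the skipped diene being stable to aqueous hydroxide at this temperature.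

**Compound list**

1 | (R)-limonene | CC1=CC[C@@H](CC1)C(C)=C | starting material
2 | (4R)-limonene 1,2-oxide, cis/trans mixture | CC12OC1C[C@@H](CC2)C(C)=C | intermediate
3 | secondary ozonide of 2 (3-methyl-1,2,4-trioxolan-3-yl in place of isopropenyl), not isolated | CC12OC1C[C@@H](CC2)C1(C)OCOO1 | intermediate
4 | (4R)-4-acetyl-1-methyl-7-oxabicyclo[4.1.0]heptane | CC12OC1C[C@@H](CC2)C(C)=O | intermediate
5 | ethyl (2E)-3-[(4R)-1-methyl-7-oxabicyclo[4.1.0]heptan-4-yl]but-2-enoate | CC12OC1C[C@@H](CC2)/C(C)=C/C(=O)OCC | intermediate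
6 | (2E)-3-[(4R)-1-methyl-7-oxabicyclo[4.1.0]heptan-4-yl]but-2-en-1-ol | CC12OC1C[C@@H](CC2)/C(C)=C/CO | intermediate
7 | methanesulfonate of 6, not isolated | CC12OC1C[C@@H](CC2)/C(C)=C/COS(C)(=O)=O | intermediate
8 | (4R)-4-[(2E)-4-bromobut-2-en-2-yl]-1-methyl-7-oxabicyclo[4.1.0]heptane | CC12OC1C[C@@H](CC2)/C(C)=C/CBr | intermediate
9 | 1-bromo-2-methylprop-1-ene | CC(C)=CBr | starting material
10 | 2-methylprop-1-enylmagnesium bromide, not isolated | CC(C)=C[Mg]Br | intermediate
11 | (4R)-1-methyl-4-[(2E)-6-methylhepta-2,5-dien-2-yl]-7-oxabicyclo[4.1.0]heptane | CC12OC1C[C@@H](CC2)/C(C)=C/CC=C(C)C | intermediate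
12 | (4R)-1-methyl-4-[(2E)-6-methylhepta-2,5-dien-2-yl]cyclohexane-1,2-diol, diastereomer mixture, not isolated | CC1(O)CC[C@H](CC1O)/C(C)=C/CC=C(C)C | intermediate
13 | (3R)-3-[(2E)-6-methylhepta-2,5-dien-2-yl]-6-oxoheptanal | CC(=O)CC[C@H](CC=O)/C(C)=C/CC=C(C)C | intermediate
14 | ethyl (2Z,5R)-2-methyl-5-[(2E)-6-methylhepta-2,5-dien-2-yl]-8-oxonon-2-enoate | CC(=O)CC[C@H](C/C=C(/C)C(=O)OCC)/C(C)=C/CC=C(C)C | intermediate
15 | (2Z,5R)-2-methyl-5-[(2E)-6-methylhepta-2,5-dien-2-yl]non-2-ene-1,8-diol, carbinol epimers | CC(O)CC[C@H](C/C=C(/C)CO)/C(C)=C/CC=C(C)C | intermediate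
16 | (5R,7Z)-9-[(tert-butyldiphenylsilyl)oxy]-8-methyl-5-[(2E)-6-methylhepta-2,5-dien-2-yl]non-7-en-2-ol, carbinol epimers | CC(O)CC[C@H](C/C=C(/C)CO[Si](c1ccccc1)(c1ccccc1)C(C)(C)C)/C(C)=C/CC=C(C)C | intermediate
17 | (5R,7Z)-9-[(tert-butyldiphenylsilyl)oxy]-8-methyl-5-[(2E)-6-methylhepta-2,5-dien-2-yl]non-7-en-2-one | CC(=O)CC[C@H](C/C=C(/C)CO[Si](c1ccccc1)(c1ccccc1)C(C)(C)C)/C(C)=C/CC=C(C)C | intermediate
18 | terminal enol diethyl phosphate of 17, not isolated | C=C(OP(=O)(OCC)OCC)CC[C@H](C/C=C(/C)CO[Si](c1ccccc1)(c1ccccc1)C(C)(C)C)/C(C)=C/CC=C(C)C | intermediate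
19 | tert-butyl{[(2Z,5R)-2-methyl-5-[(2E)-6-methylhepta-2,5-dien-2-yl]non-2-en-8-yn-1-yl]oxy}diphenylsilane | C#CCC[C@H](C/C=C(/C)CO[Si](c1ccccc1)(c1ccccc1)C(C)(C)C)/C(C)=C/CC=C(C)C | intermediate
20 | ethylene oxide | C1CO1 | starting material
21 | (E)-alkenyldimethylalane from syn methylalumination of 19 (Al on C11, new methyl on C12), not isolated | C[Al](C)/C=C(\C)CC[C@H](C/C=C(/C)CO[Si](c1ccccc1)(c1ccccc1)C(C)(C)C)/C(C)=C/CC=C(C)C | intermediate
22 | lithium alkenyl(butyl)dimethylalanate from 21, not isolated | [Li+].CCCC[Al-](C)(C)/C=C(\C)CC[C@H](C/C=C(/C)CO[Si](c1ccccc1)(c1ccccc1)C(C)(C)C)/C(C)=C/CC=C(C)C | intermediate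
23 | (3E,7R,9Z)-11-[(tert-butyldiphenylsilyl)oxy]-4,10-dimethyl-7-[(2E)-6-methylhepta-2,5-dien-2-yl]undeca-3,9-dien-1-ol | OCC/C=C(\C)CC[C@H](C/C=C(/C)CO[Si](c1ccccc1)(c1ccccc1)C(C)(C)C)/C(C)=C/CC=C(C)C | intermediate
24 | tert-butyl{[(2Z,5R,8E)-11-chloro-2,8-dimethyl-5-[(2E)-6-methylhepta-2,5-dien-2-yl]undeca-2,8-dien-1-yl]oxy}diphenylsilane | ClCC/C=C(\C)CC[C@H](C/C=C(/C)CO[Si](c1ccccc1)(c1ccccc1)C(C)(C)C)/C(C)=C/CC=C(C)C | intermediate
25 | (2Z,5R,8E)-11-chloro-2,8-dimethyl-5-[(2E)-6-methylhepta-2,5-dien-2-yl]undeca-2,8-dien-1-ol | ClCC/C=C(\C)CC[C@H](C/C=C(/C)CO)/C(C)=C/CC=C(C)C | intermediate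
26 | (2Z,5R,8E)-1-bromo-11-chloro-2,8-dimethyl-5-[(2E)-6-methylhepta-2,5-dien-2-yl]undeca-2,8-diene (C9-to-C5 dielectrophile) | CC(C)=CC/C=C(\C)[C@H](CC/C(C)=C/CCCl)C/C=C(/C)CBr | intermediate
27 | methyl acetoacetate | CC(=O)CC(=O)OC | starting material
28 | methyl (6Z,9R,12E)-15-chloro-6,12-dimethyl-9-[(2E)-6-methylhepta-2,5-dien-2-yl]-3-oxopentadeca-6,12-dienoate, present as its enolate, not isolated | ClCC/C=C(\C)CC[C@H](C/C=C(/C)CCC(=O)CC(=O)OC)/C(C)=C/CC=C(C)C | intermediate
29 | methyl (6Z,9R,12E)-15-iodo-6,12-dimethyl-9-[(2E)-6-methylhepta-2,5-dien-2-yl]-3-oxopentadeca-6,12-dienoate, present as its enolate, not isolated | ICC/C=C(\C)CC[C@H](C/C=C(/C)CCC(=O)CC(=O)OC)/C(C)=C/CC=C(C)C | intermediate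
30 | methyl (5Z,8R,11E)-5,11-dimethyl-8-[(2E)-6-methylhepta-2,5-dien-2-yl]-2-oxocyclotetradeca-5,11-diene-1-carboxylate, C8 epimers | CC(C)=CC/C=C(\C)[C@H]1C/C=C(/C)CCC(=O)C(C(=O)OC)CC/C=C(\C)CC1 | intermediate
31 | methyl (1Z,5Z,8R,11E)-5,11-dimethyl-8-[(2E)-6-methylhepta-2,5-dien-2-yl]-2-{[(trifluoromethyl)sulfonyl]oxy}cyclotetradeca-1,5,11-triene-1-carboxylate | CC(C)=CC/C=C(\C)[C@H]1C/C=C(/C)CC/C(OS(=O)(=O)C(F)(F)F)=C(/C(=O)OC)CC/C=C(\C)CC1 | intermediate
32 | methyl (1E,5Z,8R,11E)-5,11-dimethyl-8-[(2E)-6-methylhepta-2,5-dien-2-yl]cyclotetradeca-1,5,11-triene-1-carboxylate | CC(C)=CC/C=C(\C)[C@H]1C/C=C(/C)CC/C=C(/C(=O)OC)CC/C=C(\C)CC1 | intermediate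
33 | (1E,5Z,8R,11E)-5,11-dimethyl-8-[(2E)-6-methylhepta-2,5-dien-2-yl]cyclotetradeca-1,5,11-triene-1-carboxylic acid (CNP0112585.1) | CC(C)=CC/C=C(\C)[C@H]1C/C=C(/C)CC/C=C(/C(=O)O)CC/C=C(\C)CC1 | target

**Step count and risks**

Total step count: 20. Longest linear sequence: 20 steps (1 → 33); the Grignard reagent 10 is prepared within step 6.

Steps most likely to fail:

Step 17 (ring closure). The open-chain enolate may alkylate on oxygen, lose HI from the homoallylic iodide towards a conjugated diene, or react between molecules instead of closing the ring. The fallback closes the ring by forming the C7=C8 alkene in an intramolecular Horner–Wadsworth–Emmons reaction. It sets out from 26: the lithium azaenolate of acetaldehyde N,N-dimethylhydrazone (lithium diisopropylamide, THF, −78 °C) is alkylated at the allylic bromide to give the chloro hydrazone F1. NaI in acetone then gives the iodo hydrazone F2, and alkylation of the sodium salt of trimethyl phosphonoacetate (NaH, DMF) at C9 gives the phosphonoacetate hydrazone F3. Hydrolysis of the hydrazone with CuCl2 in buffered aqueous THF gives the phosphonoacetate aldehyde F4. LiCl and DBU in MeCN at high dilution should then close the ring to the E enoate (ester trans to the β-substituent, as is usual for α-alkyl phosphonoacetates), which is compound 32, where the route is rejoined; 30 and 31 are bypassed.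

Step 13 (methylalumination and epoxide opening). The alkenylalanate may open ethylene oxide sluggishly, so that protonolysis on work-up returns the unfunctionalised methyl-branched alkene, and long contact with Me3Al may erode the allylic silyl ether. The fallback replaces the epoxide opening by cross-coupling and hydroboration. It sets out from 19: the same methylalumination is quenched with I2 to give the E alkenyl iodide F5. Stille coupling with tributyl(vinyl)stannane (Pd(PPh3)4, DMF) gives the diene F6. 9-BBN should add only to the terminal vinyl group, giving the B-alkyl borane F7, and oxidation with NaOH/H2O2 gives 23, where the route is rejoined.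

Step 18 (enol triflate geometry). Sulfonylation of the macrocyclic enolate may proceed through a non-chelated enolate as well, giving both enol triflate isomers and therefore both enoate geometries after step 19. The fallback makes the alkene by dehydration. It sets out from 30: NaBH4 in MeOH gives the β-hydroxy ester F8, MsCl/Et3N gives the β-mesyloxy ester F9, and DBU-induced E1cB elimination should give the thermodynamically preferred E enoate 32, where the route is rejoined; 31 is bypassed.

Further compounds
F1 | step 17 | chloro hydrazone: (4Z,7R,10E)-13-chloro-4,10-dimethyl-7-[(2E)-6-methylhepta-2,5-dien-2-yl]trideca-4,10-dienal N,N-dimethylhydrazone | ClCC/C=C(\C)CC[C@H](C/C=C(/C)CCC=NN(C)C)/C(C)=C/CC=C(C)C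
F2 | step 17 | iodo hydrazone: the 13-iodo analogue of F1 | ICC/C=C(\C)CC[C@H](C/C=C(/C)CCC=NN(C)C)/C(C)=C/CC=C(C)C
F3 | step 17 | phosphonoacetate hydrazone: methyl 2-(dimethoxyphosphoryl) ester alkylated at C9, hydrazone at C7 | COC(=O)C(CC/C=C(\C)CC[C@H](C/C=C(/C)CCC=NN(C)C)/C(C)=C/CC=C(C)C)P(=O)(OC)OC
F4 | step 17 | phosphonoacetate aldehyde: C7 aldehyde, C8 dimethoxyphosphoryl methyl ester | COC(=O)C(CC/C=C(\C)CC[C@H](C/C=C(/C)CCC=O)/C(C)=C/CC=C(C)C)P(=O)(OC)OC
F5 | step 13 | E alkenyl iodide: iodine on C11, methyl on C12, silyl ether retained | I/C=C(\C)CC[C@H](C/C=C(/C)CO[Si](c1ccccc1)(c1ccccc1)C(C)(C)C)/C(C)=C/CC=C(C)C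
F6 | step 13 | diene: vinyl group (C9=C10) on C11 | C=C/C=C(\C)CC[C@H](C/C=C(/C)CO[Si](c1ccccc1)(c1ccccc1)C(C)(C)C)/C(C)=C/CC=C(C)C
F7 | step 13 | B-alkyl borane: 9-borabicyclo[3.3.1]nonan-9-yl on C9 | C(C/C=C(\C)CC[C@H](C/C=C(/C)CO[Si](c1ccccc1)(c1ccccc1)C(C)(C)C)/C(C)=C/CC=C(C)C)B1C2CCCC1CCC2
F8 | step 18 | β-hydroxy ester: C7 alcohol of 30, diastereomer mixture | CC(C)=CC/C=C(\C)[C@H]1C/C=C(/C)CCC(O)C(C(=O)OC)CC/C=C(\C)CC1
F9 | step 18 | β-mesyloxy ester: methanesulfonate of F8 | CC(C)=CC/C=C(\C)[C@H]1C/C=C(/C)CCC(OS(C)(=O)=O)C(C(=O)OC)CC/C=C(\C)CC1
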